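**Retrosynthetic overview**
1. Target 9 ⇐ enone 8 by substrate-controlled 1,2-reduction of the ketone (sets C6–OH last; both acetates and the benzoate are already in place).
2. 8 ⇐ α-ketol 6 by an acyloin 1,2-shift that expands the cyclopentene to the cyclohexenone and creates the C(OH)(CH2OBz) centre by chirality transfer.
3. 6 ⇐ ethynyl carbinol 5 by gold-catalysed alkyne oxidation with benzoate trapping; 5 ⇐ enone 3 + acetylide 4.
4. 3 ⇐ 2 ⇐ 1 by α′-acetoxylation and O-acetylation; the single stereocentre of 1 controls all the others.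
5. Ring order: the five-membered ring is bought in 1; the six-membered ring is formed once, in step 5.

Assumption: (R)-4-hydroxycyclopent-2-en-1-one is bought enantiopure; acyl donors and oxidants are entered as reagents that add atoms.

**Step 1**
Reactants: 1 (R)-4-hydroxycyclopent-2-en-1-one
Product: 2 (R)-4-acetoxycyclopent-2-en-1-one
Conditions: Ac2O, pyridine, DMAP (cat.), CH2Cl2, 0 °C
Reagents that add atoms: acetic anhydride CC(=O)OC(C)=O
Why: DMAP-catalysed O-acetylation of the secondary alcohol under cold, weakly basic conditions that do not trigger β-elimination; the stereocentre is untouched.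

**Step 2**
Reactants: 2 (R)-4-acetoxycyclopent-2-en-1-one
Product: 3 (4S,5R)-4,5-diacetoxycyclopent-2-en-1-one (trans)
Conditions: Mn(OAc)3·2H2O (2.5 equiv), PhH–AcOH (10:1), reflux
Reagents that add atoms: manganese(III) acetate CC(=O)[O-].CC(=O)[O-].CC(=O)[O-].[Mn+3]
Why: Mn(OAc)3 α′-acetoxylation of an enone (Mn(III) enolate, α′-keto radical, acetate ligand transfer) delivers OAc to C5 anti to the C4 acetate, and because C5 is epimerisable the trans (5R) isomer is also the thermodynamic one.

**Step 3**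
Reactants: 3 (4S,5R)-4,5-diacetoxycyclopent-2-en-1-one; 4 ethynylmagnesium bromide
Product: 5 (1R,4S,5R)-4,5-diacetoxy-1-ethynylcyclopent-2-en-1-ol
Conditions: LaCl3·2LiCl (1 equiv), THF, −78 °C; pH 7 buffer quench at −78 °C
Reagents that add atoms: none
Why: Lanthanide-mediated acetylide 1,2-addition (Grignard type) to the ketone outruns ester attack and enolisation at −78 °C, and attack anti to the adjacent C5–OAc (Felkin–Anh, steric) places the new OH cis to that acetate, setting C1 (R).

**Step 4**
Reactants: 5 (1R,4S,5R)-4,5-diacetoxy-1-ethynylcyclopent-2-en-1-ol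
Product: 6 2-[(1S,4S,5R)-4,5-diacetoxy-1-hydroxycyclopent-2-en-1-yl]-2-oxoethyl benzoate
Conditions: Mor-DalPhosAuNTf2 (5 mol %), 8-methylquinoline N-oxide (1.5 equiv), BzOH (4 equiv), PhCl, rt
Reagents that add atoms: benzoic acid O=C(O)c1ccccc1; 8-methylquinoline N-oxide Cc1cccc2ccc[n+]([O-])c12
Why: Gold-catalysed alkyne oxidation: the N-oxide attacks the internal carbon of the Au-activated terminal alkyne to give an α-oxo gold carbene at the terminal carbon, which inserts into the O–H of excess benzoic acid to give the benzoyloxymethyl ketone; no stereocentre is affected.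

**Step 5**
Reactants: 6 2-[(1S,4S,5R)-4,5-diacetoxy-1-hydroxycyclopent-2-en-1-yl]-2-oxoethyl benzoate
Product: 8 [(1R,2R,3S)-2,3-diacetoxy-1-hydroxy-6-oxocyclohex-4-en-1-yl]methyl benzoate, via β,γ-enone ketol 7 (not isolated)
Conditions: Sc(OTf)3 (10 mol %), 4 Å MS, PhMe, 80 °C
Reagents that add atoms: none
Why: Proposed new method: a convergent, thermodynamically funnelled α-ketol (acyloin) ring expansion of a 1-acylcyclopent-2-en-1-ol, in which Sc(III) chelates the tertiary OH and the ketone O and either ring bond of the carbinol carbon can shift suprafacially to the acyl carbon; shift of the acetoxy-bearing sp3 carbon gives 8 directly, whereas the probably faster alkenyl shift gives the β,γ-unsaturated ketol 7, which reaches the same 8 by reversal through 6 or by a second 1,2-shift of its CH2OBz group; 6, 7 and 8 are the only members of this manifold and 8 alone is both six-membered and a conjugated enone, so equilibration should drain into it; each chelated shift keeps the new C–OH on the face of the old one and the migrating carbon retains configuration, so C1 (R) of 8 is relayed from the carbinol carbon of 6 and C2/C3 are unchanged; closest known reaction type is the Lewis-acid α-ketol ring expansion of 1-acylcycloalkanols (D-homoannulation of 17-hydroxy-20-keto steroids), proposed here as untested on acyl cyclopentenols and as a two-path equilibration.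

**Step 6**
Reactants: 8 [(1R,2R,3S)-2,3-diacetoxy-1-hydroxy-6-oxocyclohex-4-en-1-yl]methyl benzoate
Product: 9 [(1S,2R,3S,6S)-2,3-diacetoxy-1,6-dihydroxycyclohex-4-en-1-yl]methyl benzoate (target)
Conditions: NaBH4, CeCl3·7H2O, MeOH, −78 °C; AcOH quench
Reagents that add atoms: none
Why: Luche 1,2-reduction; in the half-chair with both acetates and CH2OBz pseudo-equatorial the C1–OH is axial, so hydride should add axially and anti to that C–O bond (polar Felkin–Anh, torsional control), giving the equatorial C6–OH cis to C1–OH (6S), with the esters untouched at −78 °C.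

**Compound list**
1 | (R)-4-hydroxycyclopent-2-en-1-one | O=C1C=C[C@H](O)C1 | starting material
2 | (R)-4-acetoxycyclopent-2-en-1-one | O=C1C=C[C@H](OC(C)=O)C1 | intermediate
3 | (4S,5R)-4,5-diacetoxycyclopent-2-en-1-one | O=C1C=C[C@H](OC(C)=O)[C@H]1OC(C)=O | intermediate
4 | ethynylmagnesium bromide | C#C[Mg]Br | starting material
5 | (1R,4S,5R)-4,5-diacetoxy-1-ethynylcyclopent-2-en-1-ol | C#C[C@]1(O)C=C[C@H](OC(C)=O)[C@H]1OC(C)=O | intermediate
6 | 2-[(1S,4S,5R)-4,5-diacetoxy-1-hydroxycyclopent-2-en-1-yl]-2-oxoethyl benzoate | O=C(COC(=O)c1ccccc1)[C@]2(O)C=C[C@H](OC(C)=O)[C@H]2OC(C)=O | intermediate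
7 | [(1R,4S,5R)-4,5-diacetoxy-1-hydroxy-6-oxocyclohex-2-en-1-yl]methyl benzoate | O=C1[C@](O)(COC(=O)c2ccccc2)C=C[C@H](OC(C)=O)[C@H]1OC(C)=O | intermediate
8 | [(1R,2R,3S)-2,3-diacetoxy-1-hydroxy-6-oxocyclohex-4-en-1-yl]methyl benzoate | CC(=O)O[C@H]1C=CC(=O)[C@@](O)(COC(=O)c2ccccc2)[C@@H]1OC(C)=O | intermediate
9 | [(1S,2R,3S,6S)-2,3-diacetoxy-1,6-dihydroxycyclohex-4-en-1-yl]methyl benzoate | CC(=O)O[C@H]1C=C[C@H](O)[C@@](O)(COC(=O)c2ccccc2)[C@@H]1OC(C)=O | target

**Step count**
Total steps: 6. Longest linear sequence: 6 steps (1 → 9).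

**Three steps most likely to fail**

Step 5 (the proposed new step). The equilibration may stall at 7, and 7 has an enolisable α-acetoxy ketone that can epimerise or lose AcOH. The fallback uses only established reaction types and makes the kinetically favoured alkenyl shift the productive one. It sets out from 2 (with 4) and comes back at 8.
- Addition of 4 to 2 (LaCl3·2LiCl, THF, −78 °C) anti to the C4 acetate gives (1S,4R)-4-acetoxy-1-ethynylcyclopent-2-en-1-ol F1.
- Gold oxidation exactly as in step 4 gives 2-[(1S,4R)-4-acetoxy-1-hydroxycyclopent-2-en-1-yl]-2-oxoethyl benzoate F2.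
- A brief kinetic α-ketol ring expansion (Sc(OTf)3 cat., CH2Cl2, 0 °C), in which the alkenyl carbon shifts in preference to the CH2, gives [(1S,4R)-4-acetoxy-1-hydroxy-6-oxocyclohex-2-en-1-yl]methyl benzoate F3.
- Hydroxyl-directed epoxidation (mCPBA, CH2Cl2, 0 °C) on the face of the tertiary OH gives [(1R,2R,5R,6R)-5-acetoxy-2-hydroxy-3-oxo-7-oxabicyclo[4.1.0]heptan-2-yl]methyl benzoate F4.
- Acetolysis with inversion at the less hindered epoxide carbon (AcOH, NaOAc, 50 °C) gives [(1R,2R,3R,4R)-3,4-diacetoxy-1,2-dihydroxy-6-oxocyclohexyl]methyl benzoate F5.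
- Ac2O/Et3N/DMAP acetylates the secondary OH to [(1R,2R,3S,4R)-2,3,4-triacetoxy-1-hydroxy-6-oxocyclohexyl]methyl benzoate F6, which loses its β-acetoxy group by E1cB in the same flask to give 8.

Step 4. The tertiary propargylic OH can trap the gold carbene intramolecularly (oxetan-3-one), or the alcohol can undergo Meyer–Schuster rearrangement. The fallback builds the side chain without a carbene. It sets out from 5 and comes back at 6.
- Markovnikov hydration of the alkyne (Ph3PAuNTf2 cat., dioxane–H2O, 60 °C) gives 1-[(1S,4S,5R)-4,5-diacetoxy-1-hydroxycyclopent-2-en-1-yl]ethanone F7.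
- Bromination of the only enolisable position (CuBr2, EtOAc–CHCl3, reflux) gives 2-bromo-1-[(1S,4S,5R)-4,5-diacetoxy-1-hydroxycyclopent-2-en-1-yl]ethanone F8.
- SN2 displacement with potassium benzoate (BzOH, K2CO3, DMF, rt) gives 6.

Step 2. Under hot Mn(III)/AcOH conditions 2 may lose AcOH to cyclopentadienone, or the trans selectivity may be poor. The fallback installs the C5 oxygen by low-temperature enolate oxidation. It sets out from 1 and comes back at 3.
- TBSCl/imidazole (DMF) gives (R)-4-(tert-butyldimethylsilyloxy)cyclopent-2-en-1-one F9.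
- LiHMDS (THF, −78 °C) then 2-(phenylsulfonyl)-3-phenyloxaziridine hydroxylates the α′-enolate anti to the silyloxy group to give (4S,5R)-4-(tert-butyldimethylsilyloxy)-5-hydroxycyclopent-2-en-1-one F10.
- Ac2O with cat. FeCl3 (MeCN, 0 °C) acetylates the free OH and exchanges the silyl ether for acetate with retention, giving 3.

**Further compounds**
F1 | step 5 | (1S,4R)-4-acetoxy-1-ethynylcyclopent-2-en-1-ol | C#C[C@@]1(O)C=C[C@H](OC(C)=O)C1
F2 | step 5 | 2-[(1S,4R)-4-acetoxy-1-hydroxycyclopent-2-en-1-yl]-2-oxoethyl benzoate | O=C(COC(=O)c1ccccc1)[C@@]2(O)C=C[C@H](OC(C)=O)C2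
F3 | step 5 | [(1S,4R)-4-acetoxy-1-hydroxy-6-oxocyclohex-2-en-1-yl]methyl benzoate | O=C1C[C@@H](OC(C)=O)C=C[C@]1(O)COC(=O)c2ccccc2
F4 | step 5 | [(1R,2R,5R,6R)-5-acetoxy-2-hydroxy-3-oxo-7-oxabicyclo[4.1.0]heptan-2-yl]methyl benzoate | O=C1C[C@@H](OC(C)=O)[C@H]2O[C@H]2[C@]1(O)COC(=O)c3ccccc3
F5 | step 5 | [(1R,2R,3R,4R)-3,4-diacetoxy-1,2-dihydroxy-6-oxocyclohexyl]methyl benzoate | O=C1C[C@@H](OC(C)=O)[C@H](OC(C)=O)[C@@H](O)[C@]1(O)COC(=O)c2ccccc2
F6 | step 5 | [(1R,2R,3S,4R)-2,3,4-triacetoxy-1-hydroxy-6-oxocyclohexyl]methyl benzoate | O=C1C[C@@H](OC(C)=O)[C@H](OC(C)=O)[C@@H](OC(C)=O)[C@]1(O)COC(=O)c2ccccc2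
F7 | step 4 | 1-[(1S,4S,5R)-4,5-diacetoxy-1-hydroxycyclopent-2-en-1-yl]ethanone | CC(=O)[C@]1(O)C=C[C@H](OC(C)=O)[C@H]1OC(C)=O
F8 | step 4 | 2-bromo-1-[(1S,4S,5R)-4,5-diacetoxy-1-hydroxycyclopent-2-en-1-yl]ethanone | BrCC(=O)[C@]1(O)C=C[C@H](OC(C)=O)[C@H]1OC(C)=O
F9 | step 2 | (R)-4-(tert-butyldimethylsilyloxy)cyclopent-2-en-1-one | O=C1C=C[C@H](O[Si](C)(C)C(C)(C)C)C1
F10 | step 2 | (4S,5R)-4-(tert-butyldimethylsilyloxy)-5-hydroxycyclopent-2-en-1-one | O=C1C=C[C@H](O[Si](C)(C)C(C)(C)C)[C@H]1O
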